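The cyclopentane (C1–C5, daucane numbering) is disconnected at C4–C5 as an aldol condensation: C5 is the α-carbon of a C6 cycloheptenone carbonyl next to the quaternary C1, and C4 is a pendant isopropyl ketone. The key step exploits the 1,3-dioxygenation at C4 and C6 across the ring-fusion carbon C5. In one operation it closes the cyclopentane last, gives the C4=C5 enone and moves the ring alkene to C8=C9. The enone then relays stereochemistry: directed epoxidation and a stereospecific 1,2-hydride shift set the 4β-hydroxyl and the trans fusion. The precursor is a (6S)-6-(3-oxoalkyl)cycloheptenone made by asymmetric conjugate addition.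

Key step: step 5

Remark: daucane numbering is used for the bicyclic compounds (C1 quaternary fusion carbon with methyl, C2 and C3 ring methylenes, C4 carbinol with isopropyl, C5 fusion CH, C6 acyloxy carbon, C7 and C10 methylenes, C8 and C9 epoxide carbons); 3-methylcyclohept-2-en-1-one and 4-methylpent-1-en-3-one are taken as purchasable, and the antipode of the chiral ligand in step 4 is the one that gives the (6S) adduct.

Step 1
Reactants: 1 4-methylpent-1-en-3-one
Product: 3 2-(2-bromoethyl)-2-(propan-2-yl)-1,3-dioxolane, via bromoketone 2 (not isolated)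
Conditions: HBr (g), CH2Cl2, 0 °C; then HOCH2CH2OH, TsOH (cat.), benzene, reflux (Dean–Stark)
Reagents that add atoms: hydrogen bromide, Br; ethylene glycol, OCCO
Why: Conjugate addition of HBr to the enone followed by acid-catalysed ketalisation with azeotropic removal of water is the standard route to β-bromoethyl ketals.

Step 2
Reactants: 4 3-methylcyclohept-2-en-1-one
Product: 6 3-methylcyclohepta-2,6-dien-1-one, via silyl dienol ether 5 (not isolated)
Conditions: LiN(i-Pr)2, THF, −78 °C; Me3SiCl; then Pd(OAc)2 (1.05 equiv), MeCN, 25 °C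
Reagents that add atoms: none
Why: Kinetic α′-deprotonation and O-silylation should give the cross-conjugated silyl dienol ether, which a Saegusa–Ito oxidation converts to the dienone.

Step 3
Reactants: 6 3-methylcyclohepta-2,6-dien-1-one
Product: 8 3,6-dimethylcyclohepta-2,6-dien-1-one, via silyl enol ether 7 (not isolated)
Conditions: MeMgBr, CuBr·SMe2 (5 mol %), Me3SiCl, THF, −78 °C; then Pd(OAc)2 (1.05 equiv), MeCN, 25 °C
Reagents that add atoms: methylmagnesium bromide, C[Mg]Br
Why: Copper-catalysed conjugate addition should occur at the unsubstituted β-carbon with silyl trapping of the enolate, and a second Saegusa–Ito oxidation restores the enone, so the transient stereocentre is erased and an achiral dienone results.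

Step 4
Reactants: 8 3,6-dimethylcyclohepta-2,6-dien-1-one; 3 2-(2-bromoethyl)-2-(propan-2-yl)-1,3-dioxolane
Product: 12 (6S)-3,6-dimethyl-6-(4-methyl-3-oxopentyl)cyclohept-2-en-1-one, via Grignard reagent 9 (not isolated), via magnesium enolate 10 (not isolated), via ketal 11 (not isolated)
Conditions: 3, Mg, THF, 25 °C; then 8, Cu(OTf)2 (3 mol %), chiral C2-symmetric 4,5-diphenylimidazolinium chloride (NHC precursor, 4 mol %), Et2O, −30 °C; then 2 M HCl, THF, 25 °C
Reagents that add atoms: water, O
Why: Copper–NHC-catalysed asymmetric conjugate addition of a Grignard reagent to a β-methyl cyclic enone should set the quaternary C1 by ligand-controlled facial attack (the two enone arms of 8 are homotopic and enolate 10 blocks a second addition), after which aqueous acid protonates the enolate and hydrolyses the dioxolane.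

Step 5
Reactants: 12 (6S)-3,6-dimethyl-6-(4-methyl-3-oxopentyl)cyclohept-2-en-1-one
Product: 16 (1R)-dauca-4,8-dien-6-one, via potassium dienolate 13 (not isolated), via aldol adduct 14 (not isolated), via potassium trienolate 15 (not isolated)
Conditions: KOtBu (2.5 equiv), t-BuOH/THF, 0 to 40 °C; then inverse quench into AcOH, THF, −78 °C
Reagents that add atoms: none
Why: Excess KOtBu holds the substrate as the extended dienolate 13, which by α-reprotonation feeds the C5 enolate; this adds to the C4 ketone, E1cB loss of water gives the tetrasubstituted enone, and the enone is at once deprotonated at C7 to trienolate 15, so that the cold acid quench protonates kinetically at C7 and leaves the ring alkene at C8=C9. The closest known reactions are the base-mediated aldol condensation of 1,6-diketones to 2-acylcyclopentenes and the deconjugation of enones by kinetic α-protonation of their dienolates. The cyclopentane closes in the 5-(enolexo)-exo-trig mode, whereas the alternative closures (C3 onto C6, C7 onto C4) would give bridged or seven-membered aldols that cannot dehydrate and should revert. No stereocentre is created, since C4 and C5 become sp2 on purpose, and C1 is untouched. The step needs positional selectivity for the ring alkene, which rests on the kinetic preference for α-protonation of dienolates and on C7–H of 16 being far more acidic than the γ-hydrogens at C3 and on the isopropyl group.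

Step 6
Reactants: 16 (1R)-dauca-4,8-dien-6-one
Product: 17 (1R,6R)-dauca-4,8-dien-6-ol
Conditions: (S)-2-methyl-CBS-oxazaborolidine (20 mol %), catecholborane, toluene, −78 °C
Reagents that add atoms: none
Why: In this Corey–Bakshi–Shibata reduction the tetrasubstituted alkenyl arm acts as the large group, so the (S)-catalyst should deliver hydride to the α face (also the face away from the angular methyl) and set the 6β-hydroxyl (6R) by 1,2-reduction only.

Step 7
Reactants: 17 (1R,6R)-dauca-4,8-dien-6-ol
Product: 18 (1R,4R,5S,6R)-4,5-epoxydauc-8-en-6-ol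
Conditions: VO(acac)2 (5 mol %), t-BuOOH, CH2Cl2, 0 °C
Reagents that add atoms: tert-butyl hydroperoxide, CC(C)(C)OO
Why: In this hydroxyl-directed vanadium epoxidation the allylic C4=C5 alkene should react much faster than the homoallylic C8=C9 alkene, and oxygen is delivered syn to the 6β-hydroxyl, which sets C4 and C5 as the 4β,5β-epoxide.

Step 8
Reactants: 18 (1R,4R,5S,6R)-4,5-epoxydauc-8-en-6-ol
Product: 21 (1R,4R,5R)-4-hydroxydauc-8-en-6-one, via epoxy silyl ether 19 (not isolated), via silyloxy ketone 20 (not isolated)
Conditions: Me3SiOTf (1.3 equiv), 2,6-lutidine, CH2Cl2, −78 to −50 °C; then citric acid, MeOH, 0 °C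
Reagents that add atoms: none
Why: In this semipinacol rearrangement of a 2,3-epoxy silyl ether the silyl triflate activates the epoxide and the C6–H anti to the C5–O bond migrates to C5 with inversion while C6 becomes the carbonyl, so C5–H should be α (trans ring fusion) and C4 keeps its β-oxygen, after which mild acid cleaves the tertiary silyl ether.

Step 9
Reactants: 21 (1R,4R,5R)-4-hydroxydauc-8-en-6-one
Product: 22 (1R,4R,5S,6S)-dauc-8-ene-4,6-diol
Conditions: Me4NBH(OAc)3, MeCN/AcOH, −30 °C
Reagents that add atoms: none
Why: In this Evans–Saksena reduction the 4β-hydroxyl binds the triacetoxyborohydride and delivers hydride intramolecularly to the face of the C6 carbonyl on which C4 lies, which should give the 6α-alcohol (1,3-anti diol) under mildly acidic conditions that avoid enolisation at C5 and C7.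

Step 10
Reactants: 22 (1R,4R,5S,6S)-dauc-8-ene-4,6-diol
Product: 23 (1R,4R,5S,6S,8R,9S)-8,9-epoxydaucane-4,6-diol
Conditions: VO(acac)2 (5 mol %), t-BuOOH, CH2Cl2, 0 to 25 °C
Reagents that add atoms: tert-butyl hydroperoxide, CC(C)(C)OO
Why: In this homoallylic-alcohol-directed vanadium epoxidation the 6α-hydroxyl should deliver oxygen to the α face of the only alkene, which is also the face away from the angular methyl, setting C8 (R) and C9 (S).

Step 11
Reactants: 23 (1R,4R,5S,6S,8R,9S)-8,9-epoxydaucane-4,6-diol; 24 4-acetoxybenzoyl chloride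
Product: 25 (1R,4R,5S,6S,8R,9S)-8,9-epoxy-4-hydroxydaucan-6-yl 4-acetoxybenzoate
Conditions: pyridine, DMAP (10 mol %), CH2Cl2, 0 to 25 °C
Reagents that add atoms: none
Why: Acylation of the secondary 6-hydroxyl with an acid chloride under nucleophilic catalysis should leave the tertiary 4-hydroxyl untouched, and the basic medium protects the epoxide.

Step 12
Reactants: 25 (1R,4R,5S,6S,8R,9S)-8,9-epoxy-4-hydroxydaucan-6-yl 4-acetoxybenzoate
Product: 26 target
Conditions: K2CO3 (0.2 equiv), MeOH, 0 °C
Reagents that add atoms: none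
Why: Base-catalysed methanolysis should cleave the phenolic acetate chemoselectively, because it is far more reactive than the hindered secondary benzoate, and should leave epoxide and tertiary alcohol intact.

Compound list

1 | 4-methylpent-1-en-3-one | CC(C)C(=O)C=C | starting material
2 | 1-bromo-4-methylpentan-3-one | CC(C)C(=O)CCBr | intermediate
3 | 2-(2-bromoethyl)-2-(propan-2-yl)-1,3-dioxolane | CC(C)C1(CCBr)OCCO1 | intermediate
4 | 3-methylcyclohept-2-en-1-one | CC1=CC(=O)CCCC1 | starting material
5 | trimethyl[(6-methylcyclohepta-1,6-dien-1-yl)oxy]silane | CC1=CC(O[Si](C)(C)C)=CCCC1 | intermediate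
6 | 3-methylcyclohepta-2,6-dien-1-one | CC1=CC(=O)C=CCC1 | intermediate
7 | trimethyl[(3,6-dimethylcyclohepta-1,6-dien-1-yl)oxy]silane (racemic) | CC1CCC(C)=CC(O[Si](C)(C)C)=C1 | intermediate
8 | 3,6-dimethylcyclohepta-2,6-dien-1-one | CC1=CC(=O)C=C(C)CC1 | intermediate
9 | {2-[2-(propan-2-yl)-1,3-dioxolan-2-yl]ethyl}magnesium bromide | CC(C)C1(CC[Mg]Br)OCCO1 | intermediate
10 | bromomagnesium dienolate of 11 | CC(C)C1(CC[C@]2(C)CCC(C)=CC(O[Mg]Br)=C2)OCCO1 | intermediate
11 | (6S)-3,6-dimethyl-6-{2-[2-(propan-2-yl)-1,3-dioxolan-2-yl]ethyl}cyclohept-2-en-1-one | CC(C)C1(CC[C@]2(C)CCC(C)=CC(=O)C2)OCCO1 | intermediate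
12 | (6S)-3,6-dimethyl-6-(4-methyl-3-oxopentyl)cyclohept-2-en-1-one | CC(C)C(=O)CC[C@]1(C)CCC(C)=CC(=O)C1 | intermediate
13 | extended potassium dienolate of 12 | CC(C)C(=O)CC[C@]1(C)CC=C(C)C=C([O-])C1.[K+] | intermediate
14 | aldol adduct (1R)-4-hydroxydauc-8-en-6-one, C4 and C5 not defined | CC(C)C1(O)CC[C@]2(C)CC=C(C)CC(=O)C12 | intermediate
15 | potassium trienolate of 16 | CC(C)C1=C2C([O-])=CC(C)=CC[C@@]2(C)CC1.[K+] | intermediate
16 | (1R)-dauca-4,8-dien-6-one | CC(C)C1=C2C(=O)CC(C)=CC[C@@]2(C)CC1 | intermediate
17 | (1R,6R)-dauca-4,8-dien-6-ol (6β-OH) | CC(C)C1=C2[C@H](O)CC(C)=CC[C@@]2(C)CC1 | intermediate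
18 | (1R,4R,5S,6R)-4,5-epoxydauc-8-en-6-ol (4β,5β-epoxide, 6β-OH) | CC(C)[C@@]12O[C@@]13[C@H](O)CC(C)=CC[C@@]3(C)CC2 | intermediate
19 | trimethylsilyl ether of 18 | CC(C)[C@@]12O[C@@]13[C@H](O[Si](C)(C)C)CC(C)=CC[C@@]3(C)CC2 | intermediate
20 | (1R,4R,5R)-4-(trimethylsilyloxy)dauc-8-en-6-one | CC(C)[C@]1(O[Si](C)(C)C)CC[C@]2(C)CC=C(C)CC(=O)[C@H]21 | intermediate
21 | (1R,4R,5R)-4-hydroxydauc-8-en-6-one (4β-OH, 5α-H) | CC(C)[C@]1(O)CC[C@]2(C)CC=C(C)CC(=O)[C@H]21 | intermediate
22 | (1R,4R,5S,6S)-dauc-8-ene-4,6-diol | CC(C)[C@]1(O)CC[C@]2(C)CC=C(C)C[C@H](O)[C@H]21 | intermediate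
23 | (1R,4R,5S,6S,8R,9S)-8,9-epoxydaucane-4,6-diol | CC(C)[C@]1(O)CC[C@]2(C)C[C@@H]3O[C@]3(C)C[C@H](O)[C@H]21 | intermediate
24 | 4-acetoxybenzoyl chloride | CC(=O)Oc1ccc(cc1)C(Cl)=O | starting material
25 | (1R,4R,5S,6S,8R,9S)-8,9-epoxy-4-hydroxydaucan-6-yl 4-acetoxybenzoate | CC(C)[C@]1(O)CC[C@]2(C)C[C@@H]3O[C@]3(C)C[C@H](OC(=O)c3ccc(OC(C)=O)cc3)[C@H]21 | intermediate
26 | (1R,4R,5S,6S,8R,9S)-8,9-epoxy-4-hydroxydaucan-6-yl 4-hydroxybenzoate | CC(C)[C@]1(O)CC[C@]2(C)C[C@@H]3O[C@]3(C)C[C@H](OC(=O)c3ccc(O)cc3)[C@H]21 | target

Total step count: 12. Longest linear sequence: 11 steps (steps 2 to 12, from 4); step 1 is a one-step side branch that joins in step 4.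

Steps most likely to fail

Step 5. The alkene positions may scramble: γ-protonation of the trienolate, or deprotonation at C3 after leakage to the cross-conjugated dienone, would give isomeric enones, and the chain enolate may add to the conjugated enone before deconjugation. The fallback separates deconjugation from ring closure. It sets out from ketal 11, obtained by ending step 4 with aqueous NH4Cl in place of HCl. Treatment with KOtBu in t-BuOH and a cold AcOH quench should give (6R)-3,6-dimethyl-6-{2-[2-(propan-2-yl)-1,3-dioxolan-2-yl]ethyl}cyclohept-3-en-1-one F1, a stage at which only one ring γ-methylene can be deprotonated. PPTS in wet acetone should then unmask (6R)-3,6-dimethyl-6-(4-methyl-3-oxopentyl)cyclohept-3-en-1-one F2. Aldol condensation of this already deconjugated diketone with 1.1 equiv of KOtBu in THF at −20 to 0 °C, again quenched cold with AcOH, comes back to the route at 16.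

Step 8. The epoxide may ionise at C4 instead of C5, or C7 may migrate in place of hydride, which would lead to elimination or ring-contracted products. The fallback sets out from 18. Dess–Martin oxidation should give (1R,4R,5R)-4,5-epoxydauc-8-en-6-one F3. SmI2 in THF/MeOH at −90 °C cleaves the C5–O bond of an α,β-epoxy ketone regiospecifically. Protonation of the samarium enolate, which is chelated to the 4β-alkoxide, from the opposite α face should come back to the route at 21.

Step 4. Facial selectivity may be poor on the cross-conjugated dienone with a functionalised Grignard reagent, and 1,2-addition may compete. The fallback sets out from 8 and 3 and uses an alkylzirconium nucleophile. Dehydrobromination of 3 (KOtBu, THF) should give 2-ethenyl-2-(propan-2-yl)-1,3-dioxolane F4. Hydrozirconation with Cp2ZrHCl gives chlorobis(cyclopentadienyl){2-[2-(propan-2-yl)-1,3-dioxolan-2-yl]ethyl}zirconium F5. Asymmetric conjugate addition of F5 to 8 with CuCl, AgNTf2 and a chiral phosphoramidite (Me3SiCl, Et2O) comes back to the route at 11, which is hydrolysed as in step 4.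

Further compounds

F1 | step 5 | (6R)-3,6-dimethyl-6-{2-[2-(propan-2-yl)-1,3-dioxolan-2-yl]ethyl}cyclohept-3-en-1-one | CC(C)C1(CC[C@]2(C)CC=C(C)CC(=O)C2)OCCO1
F2 | step 5 | (6R)-3,6-dimethyl-6-(4-methyl-3-oxopentyl)cyclohept-3-en-1-one | CC(C)C(=O)CC[C@]1(C)CC=C(C)CC(=O)C1
F3 | step 8 | (1R,4R,5R)-4,5-epoxydauc-8-en-6-one | CC(C)[C@@]12O[C@@]13C(=O)CC(C)=CC[C@@]3(C)CC2
F4 | step 4 | 2-ethenyl-2-(propan-2-yl)-1,3-dioxolane | CC(C)C1(C=C)OCCO1
F5 | step 4 | chlorobis(cyclopentadienyl){2-[2-(propan-2-yl)-1,3-dioxolan-2-yl]ethyl}zirconium | CC(C)C1(CC[Zr](Cl)(C2C=CC=C2)C2C=CC=C2)OCCO1
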